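**Conventions and remarks.** Carbon atoms keep the hydroazulene locants of the target (C1–C8a) in every intermediate, including the monocyclic ones. β is the face of the bicycle that carries H-3a and the C8a methyl group; α is the opposite face. Three design remarks on the chemistry:

- The six-membered ring that enters the key step carries no methyl group on C6; the methyl is attached in step 23. A C6 stereocentre at that stage cannot be tied reliably to C3a, and its two C3a epimers would become enantiomers once C6 turns trigonal.
- The thioacetal is an S-phenyl one, so the later Pummerer reaction can only take place at C2.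
- C3 of the key-step precursor has the configuration that places the isopropyl group equatorially in the cyclisation chair.

## Analysis of the target

The target 41 is a cis-fused hydroazulene: a cyclopentane (C1, C2, C3, C3a, C8a) fused to a cycloheptene (C3a, C4–C8, C8a) with a C5=C6 alkene. It carries isopropyl on C3, methyl on C6 and C8a, and oxygen on C2, C3, C4 and C8. Its six stereocentres (2S,3R,3aR,4S,8S,8aS) are contiguous around the ring fusion: H-3a, the C8a methyl, the C8 hydroxyl, the C3 hydroxyl and the C2 acetate are β, while the C3 isopropyl and the C4 aroyloxy group are α. The sensitive groups are a secondary acetate next to a free tertiary alcohol (acyl migration), an allylic 4-hydroxybenzoate with a free phenol (solvolysis, base), and a tertiary C3 carbinol β to C4, which invites retro-aldol cleavage and C3a epimerisation whenever C4 is a ketone. The difficulty lies in the quaternary C8a flanked by the C8 carbinol and the ring fusion, in the cis fusion, and in telling four oxygen functions apart. The strategy rests on one feature: the C8 oxygen sits directly beside the quaternary ring-fusion carbon C8a of a cis-fused five–seven system. That array is the signature of a cationic cyclisation followed by a pinacol-type 1,2-shift, which turns a 1-alkenylcyclohexanol into a cycloheptanone carrying a new cyclopentane. The remaining functionality (C2/C3 diol, C4 oxygen, C5=C6 alkene) then has to be reachable from what that step leaves behind: a C2 sulfur substituent and a C4=C5 alkene.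

## Retrosynthetic reasoning

**C4 ester and silyl groups (41 ⇒ 40 ⇒ 38 + 39).** The allylic aroyl ester is the most fragile bond, so it is cut first and formed last but one. The phenol and the C8 hydroxyl stay silylated until the final step, so one fluoride treatment releases both.

**C6 methyl and C4 configuration (38 ⇒ 37 ⇒ 33).** The C6–CH3 bond is cut to the enone 33: conjugate addition and re-oxidation put the methyl on C6 and leave the C5=C6 alkene. The C4 alcohol is set from the ketone 37 by hydride delivery from the neighbouring C3 hydroxyl. This gives the anti 1,3-diol and removes any dependence on the face from which C4 was first oxidised.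

**C4 oxygen (33 ⇒ 30 ⇒ 27).** The C4–O bond and the C5=C6 alkene are traced back to the C4=C5 alkene of the key-step product, through epoxide 27 and a 1,3-transposition. Because C6 is a methylene group at this stage, either epoxide face can be used.

**C2/C3 diol (29 ⇒ 28 ⇒ 26 ⇒ 24 ⇒ 21).** The cis diol comes from a C2=C3 alkene, attacked on the β face of the cyclopentene. The alkene comes from the C2 ketone 24 via its enol triflate 26. The ketone is the Pummerer product of the C2 sulfide that the key step delivers. The cycloheptene is epoxidised while C2=C3 is still an unreactive enol triflate, so the two alkenes never compete.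

**Key disconnection (19 ⇒ 16).** C1–C2 and C3a–C8a are cut and C3a–C8 is re-formed. This unravels both rings of 19 to a cyclohexene carrying an isopropenyl group and a silyloxy group on C8 and a thioacetal side chain on C3a. The forward step must form two bonds and the quaternary centre, and must translate the single ring stereocentre C3a into the cis fusion.

**C8–C8a (16 ⇒ 13 + 14).** Carbonyl addition of 14 to ketone 13 on the face opposite the C3a side chain gives the trans arrangement the cyclisation needs.

**Side-chain oxidation level and C3 (13 ⇒ 12 ⇒ 10).** The cis-fused lactone 10 serves two purposes. Its α-carbon C3 can be equilibrated to the convex-face isopropyl epimer. Its carbonyl can be taken to the aldehyde level and thioacetalised without a free β,γ-unsaturated keto aldehyde ever appearing.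

**C3a–C3 and absolute configuration (10 ⇒ 7 ⇒ 4 ⇒ 2 + 3 ⇒ 1).** The C3a–C3 bond is cut in the sense of an Ireland–Claisen rearrangement of ester 4. This moves the alkene to C4=C5 and transfers the configuration of the carbinol carbon of 2 to C3a. Alcohol 2 comes from enantioselective reduction of the achiral enone 1, whose ketal is the future C8 carbonyl.

## Alternatives that were turned down

**Alternative 1:** C3a–C8a is cut as a [3,3] shift on the seven-membered ring alone. C3 (a carboxyl carbon) and C2 are tied through oxygen in the eleven-membered lactone A1; its silyl ketene acetal would rearrange (Ireland–Claisen) to the cycloheptene acid A2 as the allylic C2–O bond breaks.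
- For: the quaternary C8a and C3a are set together in a pericyclic step. A2 already holds the C4 and C8 oxygens and the C5=C6 alkene with its methyl group. On the seven-membered ring this alternative is clearly stronger than the chosen route, which spends eight steps there after the key step.
- Against: A1 is a medium ring with two trisubstituted alkenes of fixed geometry and is costly to close. Its transannular transition state can be chair- or boat-like, so the C3a/C8a relationship is not secure. A2 offers only a vinyl and a carboxyl group from which the whole cyclopentane (C1–C2 and C2–C3 bonds, isopropyl, two oxygen stereocentres) must still be built.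
- Comparison: the chosen route closes both rings in one step from a six-membered ring made in nine steps and leaves C2 functionalised.

**Alternative 2:** The C3–C3a bond is made by intramolecular cyclopropanation. Diazoketone A3 (C3 diazo carbon bearing isopropyl, C2 ketone, C1 attached to C8a of a preformed cycloheptene) would give the tricyclic ketone A4 with Rh2(O2CCPh3)4; the extra C3–C4 bond is cleaved later.
- For: intramolecular delivery guarantees the cis fusion, the C2 ketone is in place, and opening the cyclopropane could bring in the C4 oxygen. On C2 and C4 functionality it is stronger than the chosen route.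
- Against: it presupposes an enantiopure cycloheptene that already contains the quaternary C8a next to the C8 oxygen, which is the hardest part of the problem. A carbenoid flanked by an isopropyl group is prone to 1,2-hydride shift. The regiochemistry of cyclopropane cleavage (C3–C4 against C3–C3a) and the later hydroxylation of C3 are open.
- Comparison: the chosen route creates the seven-membered ring and C8a in the key step itself and pays with a regiochemical question at C2/C3 (step 15).

**Alternative 3:** C1–C8a and C3–C3a are cut together in a (3+2) sense. Cycloheptenone A5 and allenylsilane A6 would combine under TiCl4 (Danheiser annulation) to the silylcyclopentene A7.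
- For: the route is convergent. A7 has the C2=C3 alkene exactly where the diol is needed, with no enolisation ambiguity, and a C4 ketone; for the five-membered ring it is stronger than the chosen route.
- Against: the enone β-carbon C8a already bears a methyl group, so the allene must attack a β,β-disubstituted enone to form the quaternary centre, where this annulation is sluggish. Facial control on a flexible seven-membered enone rests on the C8 silyloxy group alone. A5, with two stereocentres, needs its own multistep synthesis, and the vinylsilane must be protodesilylated.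
- Comparison: the chosen route derives the cis fusion from the mechanism (suprafacial shift) rather than from facial bias, and starts from a commercial six-membered ring.

Key step: step 10

## Route

Step 1
Reactants: 1 1,4-dioxaspiro[4.5]dec-6-en-8-one
Product: 2 (S)-1,4-dioxaspiro[4.5]dec-6-en-8-ol
Conditions: (R)-2-methyl-CBS-oxazaborolidine (10 mol %), catecholborane, toluene, −78 °C
Reagents that add atoms: none
Why: CBS reduction: the oxazaborolidine–borane complex delivers hydride 1,2 to the enone with the alkenyl arm as the large group, which should set the carbinol carbon (future C5) as S; this is the only source of absolute configuration in the route.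

Step 2
Reactants: 2 (S)-1,4-dioxaspiro[4.5]dec-6-en-8-ol; 3 3-methylbutanoyl chloride
Product: 4 (S)-1,4-dioxaspiro[4.5]dec-6-en-8-yl 3-methylbutanoate
Conditions: pyridine, DMAP (cat.), CH2Cl2, 0 °C to rt
Reagents that add atoms: none
Why: Acylation of a secondary allylic alcohol under nucleophilic catalysis; the stereocentre is not touched.

Step 3
Reactants: 4 (S)-1,4-dioxaspiro[4.5]dec-6-en-8-yl 3-methylbutanoate
Product: 7 (2S)-3-methyl-2-[(1R)-2-oxocyclohex-5-en-1-yl]butanoic acid, via silyl ketene acetal 5 (not isolated), via silyl ester 6 (not isolated)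
Conditions: LiN(i-Pr)2, Me3SiCl, THF, −78 °C, then 60 °C; then PPTS, acetone–H2O, 40 °C
Reagents that add atoms: water, O
Why: Ireland–Claisen rearrangement: the suprafacial [3,3] shift forms the C3a–C3 bond on the face of the departing C5–O bond, so C3a should be fixed as R by chirality transfer while the alkene moves to C4=C5. Mild acid then frees the acid and the C8 ketone without conjugating the β,γ-enone. The C3 configuration (drawn as expected from the E ketene acetal through a chair) is of no consequence because it is equilibrated in step 5.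

Step 4
Reactants: 7 (2S)-3-methyl-2-[(1R)-2-oxocyclohex-5-en-1-yl]butanoic acid
Product: 9 (3S,3aR,7aR)-3-isopropyl-3a,6,7,7a-tetrahydro-1-benzofuran-2(3H)-one, via hydroxy acid 8 (not isolated)
Conditions: LiBH(s-Bu)3 (2.5 equiv), THF, −78 °C; NaOH, H2O2; then 1 M HCl, rt
Reagents that add atoms: none
Why: The bulky hydride should attack the C8 ketone from the face away from the C3a side chain to give the cis hydroxy acid, which lactonises on acidification to the cis-fused γ-lactone. Only the cis alcohol closes easily, which also secures C8 for the next steps.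

Step 5
Reactants: 9 (3S,3aR,7aR)-3-isopropyl-3a,6,7,7a-tetrahydro-1-benzofuran-2(3H)-one
Product: 10 (3R,3aR,7aR)-3-isopropyl-3a,6,7,7a-tetrahydro-1-benzofuran-2(3H)-one
Conditions: t-BuOK (0.2 equiv), t-BuOH–THF, rt; AcOH quench
Reagents that add atoms: none
Why: Base-mediated epimerisation through the lactone enolate: under thermodynamic control the isopropyl group should settle on the convex face, trans to the C3a–C4 bond. This is the C3 configuration that the cyclisation chair of step 10 needs; C3a is not acidic and stays.

Step 6
Reactants: 10 (3R,3aR,7aR)-3-isopropyl-3a,6,7,7a-tetrahydro-1-benzofuran-2(3H)-one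
Product: 12 2-[3-methyl-1,1-bis(phenylthio)butan-2-yl]cyclohex-3-en-1-ol (hydroxyl cis to the side chain; C3a and C3 as in 10), via lactol 11 (not isolated)
Conditions: i-Bu2AlH, CH2Cl2, −78 °C; then PhSH (2.5 equiv), BF3·OEt2, CH2Cl2, −20 °C
Reagents that add atoms: thiophenol, Sc1ccccc1
Why: Half-reduction of the lactone to the lactol, then Lewis acid-mediated thioacetalisation of the masked aldehyde; ring opening to the acyclic dithioacetal releases the C8 hydroxyl and touches no stereocentre.

Step 7
Reactants: 12 2-[3-methyl-1,1-bis(phenylthio)butan-2-yl]cyclohex-3-en-1-ol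
Product: 13 2-[3-methyl-1,1-bis(phenylthio)butan-2-yl]cyclohex-3-en-1-one (C3a and C3 as in 10)
Conditions: Dess–Martin periodinane, pyridine, CH2Cl2, 0 °C
Reagents that add atoms: none
Why: Dess–Martin oxidation under buffered, non-basic conditions should give the β,γ-unsaturated ketone without epimerising C3a or moving the alkene into conjugation; thioacetals tolerate the reagent.

Step 8
Reactants: 13 2-[3-methyl-1,1-bis(phenylthio)butan-2-yl]cyclohex-3-en-1-one; 14 isopropenylmagnesium bromide
Product: 15 1-isopropenyl-2-[3-methyl-1,1-bis(phenylthio)butan-2-yl]cyclohex-3-en-1-ol (isopropenyl trans and hydroxyl cis to the side chain)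
Conditions: CeCl3 (anhydrous), THF, −78 °C
Reagents that add atoms: none
Why: Organocerium addition: the low basicity suppresses enolisation of the ketone with its acidic C3a–H, and the nucleophile should enter anti to the C3a side chain, which sets C8 with isopropenyl trans to the side chain.

Step 9
Reactants: 15 1-isopropenyl-2-[3-methyl-1,1-bis(phenylthio)butan-2-yl]cyclohex-3-en-1-ol
Product: 16 trimethylsilyl ether of 15 ({1-isopropenyl-2-[3-methyl-1,1-bis(phenylthio)butan-2-yl]cyclohex-3-en-1-yl}oxytrimethylsilane)
Conditions: N-(trimethylsilyl)imidazole, CH2Cl2, rt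
Reagents that add atoms: N-(trimethylsilyl)imidazole, C[Si](C)(C)n1ccnc1
Why: Silylation of the tertiary alcohol with a neutral silyl donor that leaves the thioacetal and the alkenes alone; the silyl ether is the pinacol terminus of the next step.

Step 10
Reactants: 16 {1-isopropenyl-2-[3-methyl-1,1-bis(phenylthio)butan-2-yl]cyclohex-3-en-1-yl}oxytrimethylsilane
Product: 19 3-isopropyl-8a-methyl-2-(phenylthio)-2,3,3a,6,7,8a-hexahydro-1H-azulen-8-one (cis-fused; H-3a, 8a-methyl and 3-isopropyl β; 2-phenylthio α), via phenylthionium ion 17 (not isolated), via tertiary carbocation 18 (not isolated)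
Conditions: Me2S(SMe)BF4 (1.3 equiv), CH2Cl2, −45 to 0 °C
Reagents that add atoms: none
Why: The sulfonium salt methylthiolates one sulfur of the dithioacetal, and loss of methyl phenyl disulfide gives the thionium ion 17 at C2. The CH2 terminus of the isopropenyl group attacks C2 (C1–C2 bond) in a 6-endo Prins cyclisation through a chair in which the cyclohexene is trans-fused (C4 and C7 equatorial, H-3a and the silyloxy group axial) and the C3 isopropyl group is equatorial, giving the tertiary cation 18. The C8–C3a bond then shifts suprafacially to C8a with retention at C3a, while the silyloxy oxygen becomes the C8 carbonyl and the silyl group is lost; the Prins ring thus contracts to the cyclopentane (closed by the 1,2-shift, not by direct attack) and the cyclohexene grows to the cycloheptenone. The closest known reaction type is the Prins–pinacol ring-enlarging cyclopentane annulation of 1-alkenylcycloalkanol silyl ethers, including thionium-initiated cases. C8a is set because C3a can only arrive on the face of the cation on which it already sits, so H-3a and the methyl group end up cis; C3a and C3 are carried over from 16, and the C2 configuration (arylthio equatorial) is of no consequence. The step needs attack by the 1,1-disubstituted alkene rather than the ring alkene, which is secured because only the former gives a tertiary cation in an unstrained ring. It also needs migration of C3a rather than C7, which is secured by the trans arrangement from step 8: it leaves C7 equatorial on the Prins ring and out of alignment, whereas C3a is a ring bond and allylic.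

Step 11
Reactants: 19 3-isopropyl-8a-methyl-2-(phenylthio)-2,3,3a,6,7,8a-hexahydro-1H-azulen-8-one
Product: 20 3-isopropyl-8a-methyl-2-(phenylthio)-1,2,3,3a,6,7,8,8a-octahydroazulen-8-ol (8β-hydroxyl, 8S)
Conditions: (R)-2-methyl-CBS-oxazaborolidine (20 mol %), catecholborane, toluene, −40 °C
Reagents that add atoms: none
Why: CBS reduction under reagent control: the catalyst should bind the ketone with the quaternary C8a as the large group and deliver hydride to the α face, giving the 8S alcohol with the hydroxyl cis to the C8a methyl. Catalyst control is chosen because both faces of this ketone are flanked, by the methyl and by the five-membered ring.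

Step 12
Reactants: 20 3-isopropyl-8a-methyl-2-(phenylthio)-1,2,3,3a,6,7,8,8a-octahydroazulen-8-ol
Product: 21 8β-(tert-butyldimethylsilyloxy)-3-isopropyl-8a-methyl-2-(phenylthio)-1,2,3,3a,6,7,8,8a-octahydroazulene
Conditions: t-BuMe2SiOTf, 2,6-lutidine, CH2Cl2, 0 °C
Reagents that add atoms: tert-butyldimethylsilyl trifluoromethanesulfonate, CC(C)(C)[Si](C)(C)OS(=O)(=O)C(F)(F)F
Why: Silyl protection of a hindered secondary alcohol with the silyl triflate; the ether should survive every step up to the final fluoride treatment.

Step 13
Reactants: 21 8β-(tert-butyldimethylsilyloxy)-3-isopropyl-8a-methyl-2-(phenylthio)-1,2,3,3a,6,7,8,8a-octahydroazulene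
Product: 22 the corresponding C2 phenyl sulfoxide (mixture at sulfur)
Conditions: mCPBA (1.0 equiv), CH2Cl2, −78 °C
Reagents that add atoms: 3-chloroperbenzoic acid, OOC(=O)c1cccc(Cl)c1
Why: Chemoselective sulfide oxidation: a peracid oxidises sulfur far faster than a disubstituted alkene at low temperature, and one equivalent should stop at the sulfoxide.

Step 14
Reactants: 22 C2 phenyl sulfoxide
Product: 24 8β-(tert-butyldimethylsilyloxy)-3-isopropyl-8a-methyl-3,3a,6,7,8,8a-hexahydro-1H-azulen-2-one, via trifluoroacetoxy sulfide 23 (not isolated)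
Conditions: (CF3CO)2O, 2,6-lutidine, MeCN, 0 °C; then aq. NaHCO3, rt
Reagents that add atoms: trifluoroacetic anhydride, O=C(OC(=O)C(F)(F)F)C(F)(F)F
Why: Pummerer reaction: O-acylation of the sulfoxide and loss of the C2 proton (the only α-hydrogen, since the other sulfur substituent is phenyl) give a thionium ion that trifluoroacetate traps; hydrolysis of the O,S-acetal should release the C2 ketone.

Step 15
Reactants: 24 8β-(tert-butyldimethylsilyloxy)-3-isopropyl-8a-methyl-3,3a,6,7,8,8a-hexahydro-1H-azulen-2-one
Product: 26 8β-(tert-butyldimethylsilyloxy)-3-isopropyl-8a-methyl-1,3a,6,7,8,8a-hexahydroazulen-2-yl trifluoromethanesulfonate, via silyl enol ether 25 (not isolated)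
Conditions: Me3SiCl, NaI, Et3N, MeCN, rt; then MeLi, THF, 0 °C; PhNTf2, −78 to 0 °C
Reagents that add atoms: N-phenylbis(trifluoromethanesulfonimide), O=S(=O)(N(c1ccccc1)S(=O)(=O)C(F)(F)F)C(F)(F)F
Why: Thermodynamic enolisation with iodotrimethylsilane and amine should give the more substituted silyl enol ether toward C3; methyllithium turns it regiospecifically into the lithium enolate, which is triflated on oxygen. C3 becomes trigonal here.

Step 16
Reactants: 26 enol triflate
Product: 27 4β,5β-epoxide of 26
Conditions: mCPBA, NaHCO3, CH2Cl2, 0 °C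
Reagents that add atoms: 3-chloroperbenzoic acid, OOC(=O)c1cccc(Cl)c1
Why: Peracid epoxidation: the electron-poor enol triflate is inert, so only the cycloheptene reacts, expected on the convex β face. The α-epoxide would serve equally in step 20 because C6 carries two hydrogens.

Step 17
Reactants: 27 4β,5β-epoxide of 26
Product: 28 4β,5β-epoxy-8β-(tert-butyldimethylsilyloxy)-3-isopropyl-8a-methyl-1,3a,4,5,6,7,8,8a-octahydroazulene
Conditions: Pd(PPh3)4 (5 mol %), Bu3SnH, LiCl, THF, 60 °C
Reagents that add atoms: none
Why: Palladium-catalysed reduction of the enol triflate (oxidative addition, hydride transfer from tin, reductive elimination) should give the C2=C3 alkene under neutral conditions that leave the non-allylic epoxide alone.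

Step 18
Reactants: 28 epoxy cyclopentene
Product: 29 4β,5β-epoxy-8β-(tert-butyldimethylsilyloxy)-3α-isopropyl-8a-methyldecahydroazulene-2β,3β-diol
Conditions: OsO4 (5 mol %), N-methylmorpholine N-oxide, acetone–H2O, rt
Reagents that add atoms: N-methylmorpholine N-oxide, C[N+]1([O-])CCOCC1; water, O
Why: Osmium-catalysed syn dihydroxylation: the reagent should approach the cyclopentene from the β face (H-3a and methyl) rather than the α face blocked by C4 and C8 of the seven-membered ring. This sets C2 and C3 with both hydroxyls β and the isopropyl group α, as in the target.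

Step 19
Reactants: 29 2β,3β-diol
Product: 30 2β-acetate of 29
Conditions: Ac2O, pyridine, DMAP (cat.), CH2Cl2, 0 °C
Reagents that add atoms: acetic anhydride, CC(=O)OC(C)=O
Why: Acylation distinguishes the secondary C2 hydroxyl from the hindered tertiary C3 hydroxyl.

Step 20
Reactants: 30 2β-acetate of 29
Product: 32 2β-acetoxy-8β-(tert-butyldimethylsilyloxy)-3α-isopropyl-8a-methyl-1,2,3,3a,4,7,8,8a-octahydroazulene-3β,4β-diol, via hydroxy selenide 31 (not isolated)
Conditions: (PhSe)2, NaBH4, EtOH, rt to 60 °C; then H2O2, THF, 0 °C to rt
Reagents that add atoms: none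
Why: Epoxide to allylic alcohol through a selenide: the weakly basic selenolate should open the epoxide anti at C5, the carbon remote from the ring fusion. Oxidation to the selenoxide and syn elimination away from the carbinol carbon then give the C5=C6 alkene and the C4 alcohol.

Step 21
Reactants: 32 3β,4β-diol
Product: 33 2β-acetoxy-8β-(tert-butyldimethylsilyloxy)-3β-hydroxy-3α-isopropyl-8a-methyl-2,3,3a,7,8,8a-hexahydro-1H-azulen-4-one
Conditions: Dess–Martin periodinane, NaHCO3, CH2Cl2, 0 °C
Reagents that add atoms: none
Why: Oxidation of the secondary allylic alcohol to the enone under non-basic conditions that should spare the tertiary alcohol, the cis ring fusion (C3a–H) and the β-hydroxy ketone; the C4 configuration is erased on purpose.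

Step 22
Reactants: 33 β-hydroxy enone
Product: 34 3-O-trimethylsilyl ether of 33
Conditions: Me3SiOTf, 2,6-lutidine, CH2Cl2, −78 °C
Reagents that add atoms: trimethylsilyl trifluoromethanesulfonate, C[Si](C)(C)OS(=O)(=O)C(F)(F)F
Why: Silylation caps the tertiary alcohol, so that no β-alkoxide, which could trigger retro-aldol opening of the cyclopentane, is formed in the cuprate step.

Step 23
Reactants: 34 3-O-trimethylsilyl ether of 33
Product: 37 2β-acetoxy-8β-(tert-butyldimethylsilyloxy)-3β-hydroxy-3α-isopropyl-6,8a-dimethyl-2,3,3a,7,8,8a-hexahydro-1H-azulen-4-one, via silyl enol ether 35 (not isolated), via silylated enone 36 (not isolated)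
Conditions: Me2CuLi (from MeLi and CuI), Me3SiCl, THF, −78 °C; Pd(OAc)2, MeCN, rt; citric acid, MeOH, rt
Reagents that add atoms: lithium dimethylcuprate, [Li+].C[Cu-]C
Why: Conjugate addition of the cuprate to the enone with trapping as the silyl enol ether, followed by Saegusa oxidation, should re-form the enone with the methyl group on C6. Mild acidic methanolysis then removes the tertiary trimethylsilyl ether; the transient C6 stereocentre is lost again.

Step 24
Reactants: 37 6-methyl β-hydroxy enone
Product: 38 2β-acetoxy-8β-(tert-butyldimethylsilyloxy)-3α-isopropyl-6,8a-dimethyl-1,2,3,3a,4,7,8,8a-octahydroazulene-3β,4α-diol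
Conditions: Me4NBH(OAc)3, MeCN–AcOH, −30 °C
Reagents that add atoms: none
Why: Hydroxyl-directed 1,2-reduction: the alkoxyborohydride formed at the C3 hydroxyl should deliver hydride intramolecularly to the β face of the C4 ketone, giving the anti 1,3-diol and so the 4α alcohol (4S).

Step 25
Reactants: 38 3β,4α-diol; 39 4-(tert-butyldimethylsilyloxy)benzoic acid
Product: 40 4α-[4-(tert-butyldimethylsilyloxy)benzoyl] ester of 38
Conditions: DCC, DMAP, CH2Cl2, rt
Reagents that add atoms: none
Why: Steglich esterification acylates the secondary allylic C4 alcohol; the tertiary C3 alcohol should not react.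

Step 26
Reactants: 40 bis-silyl ether ester
Product: 41 (2S,3R,3aR,4S,8S,8aS)-2-acetoxy-3,8-dihydroxy-3-isopropyl-6,8a-dimethyl-1,2,3,3a,4,7,8,8a-octahydroazulen-4-yl 4-hydroxybenzoate
Conditions: HF·pyridine, THF–pyridine, 0 °C to rt
Reagents that add atoms: none
Why: Fluoride cleavage of the aryl and the secondary alkyl silyl ethers under buffered conditions that should leave both esters and the allylic C–O bond intact.

## Compound list

1 | 1,4-dioxaspiro[4.5]dec-6-en-8-one | O=C1C=CC2(CC1)OCCO2 | starting material
2 | (S)-1,4-dioxaspiro[4.5]dec-6-en-8-ol | O[C@@H]1C=CC2(OCCO2)CC1 | intermediate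
3 | 3-methylbutanoyl chloride | CC(C)CC(=O)Cl | starting material
4 | (S)-1,4-dioxaspiro[4.5]dec-6-en-8-yl 3-methylbutanoate | CC(C)CC(=O)O[C@@H]1C=CC2(OCCO2)CC1 | intermediate
5 | (E)-trimethylsilyl ketene acetal of 4 | CC(C)/C=C(/O[Si](C)(C)C)O[C@@H]1C=CC2(OCCO2)CC1 | intermediate (not isolated)
6 | trimethylsilyl (2S)-2-[(6R)-1,4-dioxaspiro[4.5]dec-7-en-6-yl]-3-methylbutanoate | C[Si](C)(C)OC(=O)[C@@H](C(C)C)[C@H]1C=CCCC12OCCO2 | intermediate (not isolated)
7 | (2S)-3-methyl-2-[(1R)-2-oxocyclohex-5-en-1-yl]butanoic acid | OC(=O)[C@@H](C(C)C)[C@H]1C=CCCC1=O | intermediate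
8 | (2S)-2-[(1R)-cis-6-hydroxycyclohex-2-en-1-yl]-3-methylbutanoic acid | OC(=O)[C@@H](C(C)C)[C@H]1C=CCC[C@H]1O | intermediate (not isolated)
9 | (3S,3aR,7aR)-3-isopropyl-3a,6,7,7a-tetrahydro-1-benzofuran-2(3H)-one (isopropyl cis to C4) | O=C1O[C@@H]2CCC=C[C@@H]2[C@@H]1C(C)C | intermediate
10 | (3R,3aR,7aR)-3-isopropyl-3a,6,7,7a-tetrahydro-1-benzofuran-2(3H)-one (isopropyl trans to C4) | O=C1O[C@@H]2CCC=C[C@@H]2[C@H]1C(C)C | intermediate
11 | (3R,3aR,7aR)-3-isopropyl-2,3,3a,6,7,7a-hexahydro-1-benzofuran-2-ol (both anomers) | OC1O[C@@H]2CCC=C[C@@H]2[C@H]1C(C)C | intermediate (not isolated)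
12 | 2-[3-methyl-1,1-bis(phenylthio)butan-2-yl]cyclohex-3-en-1-ol, hydroxyl cis to the side chain | O[C@@H]1CCC=C[C@@H]1[C@@H](C(C)C)C(Sc2ccccc2)Sc2ccccc2 | intermediate
13 | 2-[3-methyl-1,1-bis(phenylthio)butan-2-yl]cyclohex-3-en-1-one | O=C1CCC=C[C@@H]1[C@@H](C(C)C)C(Sc2ccccc2)Sc2ccccc2 | intermediate
14 | isopropenylmagnesium bromide | C=C(C)[Mg]Br | starting material
15 | 1-isopropenyl-2-[3-methyl-1,1-bis(phenylthio)butan-2-yl]cyclohex-3-en-1-ol, isopropenyl trans to the side chain | C=C(C)[C@@]1(O)CCC=C[C@@H]1[C@@H](C(C)C)C(Sc2ccccc2)Sc2ccccc2 | intermediate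
16 | trimethylsilyl ether of 15 | C=C(C)[C@@]1(O[Si](C)(C)C)CCC=C[C@@H]1[C@@H](C(C)C)C(Sc2ccccc2)Sc2ccccc2 | intermediate
17 | phenylthionium ion at C2 derived from 16 | C=C(C)[C@@]1(O[Si](C)(C)C)CCC=C[C@@H]1[C@@H](C(C)C)C=[S+]c2ccccc2 | intermediate (not isolated)
18 | bicyclic tertiary carbocation at C8a (Prins intermediate) | C[C+]1C[C@@H](Sc2ccccc2)[C@H](C(C)C)[C@H]2C=CCC[C@]12O[Si](C)(C)C | intermediate (not isolated)
19 | 3β-isopropyl-8a-methyl-2α-(phenylthio)-2,3,3a,6,7,8a-hexahydro-1H-azulen-8-one, cis-fused | c1ccccc1S[C@@H]1C[C@]2(C)C(=O)CCC=C[C@@H]2[C@H]1C(C)C | intermediate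
20 | 8β-hydroxy analogue of 19 (8S) | c1ccccc1S[C@@H]1C[C@]2(C)[C@@H](O)CCC=C[C@@H]2[C@H]1C(C)C | intermediate
21 | 8-O-tert-butyldimethylsilyl ether of 20 | c1ccccc1S[C@@H]1C[C@]2(C)[C@@H](O[Si](C)(C)C(C)(C)C)CCC=C[C@@H]2[C@H]1C(C)C | intermediate
22 | C2 phenyl sulfoxide of 21 (both configurations at sulfur) | O=S(c1ccccc1)[C@@H]1C[C@]2(C)[C@@H](O[Si](C)(C)C(C)(C)C)CCC=C[C@@H]2[C@H]1C(C)C | intermediate
23 | 2-(phenylthio)-2-(trifluoroacetoxy) compound from 22 (C2 undefined) | FC(F)(F)C(=O)OC1(Sc2ccccc2)C[C@]3(C)[C@@H](O[Si](C)(C)C(C)(C)C)CCC=C[C@@H]3[C@H]1C(C)C | intermediate (not isolated)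
24 | 8β-(tert-butyldimethylsilyloxy)-3-isopropyl-8a-methyl-3,3a,6,7,8,8a-hexahydro-1H-azulen-2-one | O=C1C[C@]2(C)[C@@H](O[Si](C)(C)C(C)(C)C)CCC=C[C@@H]2[C@H]1C(C)C | intermediate
25 | 2-(trimethylsilyloxy) C2=C3 enol ether of 24 | C[Si](C)(C)OC1=C(C(C)C)[C@H]2C=CCC[C@H](O[Si](C)(C)C(C)(C)C)[C@@]2(C)C1 | intermediate (not isolated)
26 | C2=C3 enol triflate of 24 | O=S(=O)(OC1=C(C(C)C)[C@H]2C=CCC[C@H](O[Si](C)(C)C(C)(C)C)[C@@]2(C)C1)C(F)(F)F | intermediate
27 | 4β,5β-epoxide of 26 | O=S(=O)(OC1=C(C(C)C)[C@H]2[C@@H]3O[C@@H]3CC[C@H](O[Si](C)(C)C(C)(C)C)[C@@]2(C)C1)C(F)(F)F | intermediate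
28 | 4β,5β-epoxy-8β-(tert-butyldimethylsilyloxy)-3-isopropyl-8a-methyl-1,3a,4,5,6,7,8,8a-octahydroazulene | C1=C(C(C)C)[C@H]2[C@@H]3O[C@@H]3CC[C@H](O[Si](C)(C)C(C)(C)C)[C@@]2(C)C1 | intermediate
29 | 4β,5β-epoxy-8β-(tert-butyldimethylsilyloxy)-3α-isopropyl-8a-methyldecahydroazulene-2β,3β-diol | O[C@H]1C[C@]2(C)[C@@H](O[Si](C)(C)C(C)(C)C)CC[C@H]3O[C@H]3[C@@H]2[C@]1(O)C(C)C | intermediate
30 | 2β-acetate of 29 | CC(=O)O[C@H]1C[C@]2(C)[C@@H](O[Si](C)(C)C(C)(C)C)CC[C@H]3O[C@H]3[C@@H]2[C@]1(O)C(C)C | intermediate
31 | 5α-(phenylseleno)-3β,4β-diol from 30 | CC(=O)O[C@H]1C[C@]2(C)[C@@H](O[Si](C)(C)C(C)(C)C)CC[C@H]([Se]c3ccccc3)[C@@H](O)[C@@H]2[C@]1(O)C(C)C | intermediate (not isolated)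
32 | 2β-acetoxy-8β-(tert-butyldimethylsilyloxy)-3α-isopropyl-8a-methyl-1,2,3,3a,4,7,8,8a-octahydroazulene-3β,4β-diol | CC(=O)O[C@H]1C[C@]2(C)[C@@H](O[Si](C)(C)C(C)(C)C)CC=C[C@@H](O)[C@@H]2[C@]1(O)C(C)C | intermediate
33 | 2β-acetoxy-8β-(tert-butyldimethylsilyloxy)-3β-hydroxy-3α-isopropyl-8a-methyl-2,3,3a,7,8,8a-hexahydro-1H-azulen-4-one | CC(=O)O[C@H]1C[C@]2(C)[C@@H](O[Si](C)(C)C(C)(C)C)CC=CC(=O)[C@@H]2[C@]1(O)C(C)C | intermediate
34 | 3-O-trimethylsilyl ether of 33 | CC(=O)O[C@H]1C[C@]2(C)[C@@H](O[Si](C)(C)C(C)(C)C)CC=CC(=O)[C@@H]2[C@]1(O[Si](C)(C)C)C(C)C | intermediate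
35 | 6-methyl 4-(trimethylsilyloxy) C4=C5 enol ether from 34 (C6 undefined) | CC(=O)O[C@H]1C[C@]2(C)[C@@H](O[Si](C)(C)C(C)(C)C)CC(C)C=C(O[Si](C)(C)C)[C@@H]2[C@]1(O[Si](C)(C)C)C(C)C | intermediate (not isolated)
36 | 3-O-trimethylsilyl ether of 37 | CC(=O)O[C@H]1C[C@]2(C)[C@@H](O[Si](C)(C)C(C)(C)C)CC(C)=CC(=O)[C@@H]2[C@]1(O[Si](C)(C)C)C(C)C | intermediate (not isolated)
37 | 2β-acetoxy-8β-(tert-butyldimethylsilyloxy)-3β-hydroxy-3α-isopropyl-6,8a-dimethyl-2,3,3a,7,8,8a-hexahydro-1H-azulen-4-one | CC(=O)O[C@H]1C[C@]2(C)[C@@H](O[Si](C)(C)C(C)(C)C)CC(C)=CC(=O)[C@@H]2[C@]1(O)C(C)C | intermediate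
38 | 2β-acetoxy-8β-(tert-butyldimethylsilyloxy)-3α-isopropyl-6,8a-dimethyl-1,2,3,3a,4,7,8,8a-octahydroazulene-3β,4α-diol | CC(=O)O[C@H]1C[C@]2(C)[C@@H](O[Si](C)(C)C(C)(C)C)CC(C)=C[C@H](O)[C@@H]2[C@]1(O)C(C)C | intermediate
39 | 4-(tert-butyldimethylsilyloxy)benzoic acid | CC(C)(C)[Si](C)(C)Oc1ccc(cc1)C(=O)O | starting material
40 | 4α-[4-(tert-butyldimethylsilyloxy)benzoyl] ester of 38 | CC(=O)O[C@H]1C[C@]2(C)[C@@H](O[Si](C)(C)C(C)(C)C)CC(C)=C[C@H](OC(=O)c3ccc(O[Si](C)(C)C(C)(C)C)cc3)[C@@H]2[C@]1(O)C(C)C | intermediate
41 | (2S,3R,3aR,4S,8S,8aS)-2-acetoxy-3,8-dihydroxy-3-isopropyl-6,8a-dimethyl-1,2,3,3a,4,7,8,8a-octahydroazulen-4-yl 4-hydroxybenzoate | CC(=O)O[C@H]1C[C@]2(C)[C@@H](O)CC(C)=C[C@H](OC(=O)c3ccc(O)cc3)[C@@H]2[C@]1(O)C(C)C | target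

## Step count and least certain steps

Total: 26 steps. Longest linear sequence: 26 steps (1 to 41); compounds 3, 14 and 39 are commercial and enter directly.

**Step 10 (key step).** Most likely to go wrong: the thionium ion 17 or the cation 18 may lose a proton (vinyl sulfide or diene) before the 1,2-shift, the silyl group may be lost early, or the sulfonium salt may sulfenylate one of the alkenes; the cations are long-lived enough for these side paths if the chair is slow to form. Fallback: generate the same thionium ion by a Pummerer reaction instead of from a dithioacetal. It sets out from lactone 10: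
- LiAlH4 gives diol F1.
- (PhS)2 and Bu3P convert the primary hydroxyl into sulfide F2.
- Swern oxidation gives ketone F3.
- CeCl3-mediated addition of 14 gives tertiary alcohol F4.
- N-(trimethylsilyl)imidazole gives silyl ether F5.
- One equivalent of mCPBA gives sulfoxide F6.
- (CF3CO)2O with 2,6-di-tert-butylpyridine then produces 17, which should cyclise and rearrange to 19, where the route is rejoined.

**Step 11.** Most likely to go wrong: poor facial selectivity in the hydride addition to C8, because one face is flanked by the angular methyl and the other by the folded five-membered ring; catalyst and substrate preferences may be mismatched. Fallback: substrate-controlled reduction of 19 with the bulky hydride LiBH(s-Bu)3, which attacks along the equatorial trajectory and should give the axial alcohol; a wrong epimer is recycled by re-oxidation to 19. The route is rejoined at 20 (no further compound, F0).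

**Step 15.** Most likely to go wrong: enolisation toward C1 instead of C3, because strain between the isopropyl group and the silyloxy group lowers the preference for the more substituted enol ether, leading to the regioisomeric triflate. Fallback: a cationic mode of regiocontrol instead of enolate equilibration. Tf2O with 2,6-di-tert-butyl-4-methylpyridine O-triflates ketone 24, and the resulting oxocarbenium ion loses the proton from the more substituted carbon, giving 26 directly (no further compound, F0).

**Step 20.** Most likely to go wrong: attack of the selenolate at C4 instead of C5, or cleavage or migration of the acetate under the alcoholic conditions. Fallback: isomerise the epoxide without a nucleophile. From 30, Me3SiOTf and DBU should open the silylated epoxide by removing a proton from the unhindered C6, giving the bis(trimethylsilyl) ether F7; citric acid in MeOH then returns the route to 32.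

Further compounds
F1 | step 10 | 2-(1-hydroxy-3-methylbutan-2-yl)cyclohex-3-en-1-ol, hydroxyl cis to the side chain (diol) | O[C@@H]1CCC=C[C@@H]1[C@@H](C(C)C)CO
F2 | step 10 | 2-[3-methyl-1-(phenylthio)butan-2-yl]cyclohex-3-en-1-ol (sulfide) | O[C@@H]1CCC=C[C@@H]1[C@@H](C(C)C)CSc2ccccc2
F3 | step 10 | 2-[3-methyl-1-(phenylthio)butan-2-yl]cyclohex-3-en-1-one (ketone) | O=C1CCC=C[C@@H]1[C@@H](C(C)C)CSc2ccccc2
F4 | step 10 | 1-isopropenyl-2-[3-methyl-1-(phenylthio)butan-2-yl]cyclohex-3-en-1-ol (tertiary alcohol) | C=C(C)[C@@]1(O)CCC=C[C@@H]1[C@@H](C(C)C)CSc2ccccc2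
F5 | step 10 | trimethylsilyl ether of F4 (silyl ether) | C=C(C)[C@@]1(O[Si](C)(C)C)CCC=C[C@@H]1[C@@H](C(C)C)CSc2ccccc2
F6 | step 10 | S-oxide of F5 (sulfoxide, both configurations at sulfur) | C=C(C)[C@@]1(O[Si](C)(C)C)CCC=C[C@@H]1[C@@H](C(C)C)CS(=O)c2ccccc2
F0 | step 11 | none | none
F0 | step 15 | none | none
F7 | step 20 | 3,4-bis(O-trimethylsilyl) ether of 32 | CC(=O)O[C@H]1C[C@]2(C)[C@@H](O[Si](C)(C)C(C)(C)C)CC=C[C@@H](O[Si](C)(C)C)[C@@H]2[C@]1(O[Si](C)(C)C)C(C)C
A1 | alternative 1 | eleven-membered lactone (C3 ester carbon joined to C2 through oxygen; 4-methoxybenzyl ether at C4, silyl ether at C8) | O=C1C[C@@H](OCc2ccc(OC)cc2)/C=C(C)\C[C@H](O[Si](C)(C)C(C)(C)C)/C(C)=C/CO1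
A2 | alternative 1 | cycloheptene carboxylic acid with cis carboxyl and vinyl groups and the C8a methyl | C=C[C@]1(C)[C@@H](O[Si](C)(C)C(C)(C)C)CC(C)=C[C@H](OCc2ccc(OC)cc2)[C@@H]1C(=O)O
A3 | alternative 2 | diazoketone with the C3 diazo carbon bearing isopropyl, tethered through C1 to C8a of the cycloheptene | CC(C)C(=[N+]=[N-])C(=O)C[C@]1(C)[C@@H](O[Si](C)(C)C(C)(C)C)C[C@@H](C)CC=C1
A4 | alternative 2 | tricyclic cyclopropyl ketone (bicyclo[3.1.0]hexan-2-one fused to the cycloheptane) | O=C1C[C@]2(C)[C@@H](O[Si](C)(C)C(C)(C)C)C[C@@H](C)C[C@H]3[C@@H]2[C@@]13C(C)C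
A5 | alternative 3 | 3,6-dimethyl-4-(tert-butyldimethylsilyloxy)cyclohept-2-en-1-one (C4 ketone, C3a=C8a alkene) | CC1=CC(=O)C[C@H](C)C[C@@H]1O[Si](C)(C)C(C)(C)C
A6 | alternative 3 | (4-methylpenta-1,2-dien-3-yl)trimethylsilane | C=C=C(C(C)C)[Si](C)(C)C
A7 | alternative 3 | cis-fused 3-isopropyl-2-trimethylsilylcyclopentene on the cycloheptanone | CC(C)C1=C([Si](C)(C)C)C[C@]2(C)[C@@H](O[Si](C)(C)C(C)(C)C)C[C@@H](C)CC(=O)[C@H]12
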